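**Plan**

- Retrosynthesis: ring C is opened at O1–C2 and C2–C3 (C2 is a one-carbon unit from DMF dimethyl acetal), leaving a 2-hydroxydeoxybenzoin. Ring A is then cut at C4a–C8a to a 4-alkenyl-4-methoxycyclobutenone, and this at C5–C6 into dimethyl squarate and a vinyl anion; the C4–C4a bond goes back to an arylacetic Weinreb amide and an ethynyl Grignard reagent.
- Enabling feature: ring A carries four contiguous oxygenated carbons (C6, C7, C8, C8a), with the C6 methoxy para to the C8a oxygen. Squarate supplies C7 and C8 with their methoxy groups, and its two carbonyl carbons become C6 and C8a.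
- Forward order: ring B is purchased; the C3–C4–C4a–C5 chain is built as a ketal-protected E-vinylstannane and joined to squarate; ring A forms by electrocyclic opening and closure; ring C is closed last.
- Stereochemistry: the target has no stereocentre. Only the E geometry of the vinylmetal matters (set by syn hydrostannation), and the racemic carbinol centre of the cyclobutenone is erased on aromatisation.

Key step: step 6

Remark: all sp3 stereocentres that appear on the way (tetrahedral Weinreb adduct, cyclobutenone carbinol carbon, cyclohexadienone) are racemic and disappear later; the enaminone is drawn as its E isomer, although its geometry should not matter for ring closure.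

**Step 1**
Reactants: 1 3,4,5-trimethoxyphenylacetic acid
Product: 3 N-methoxy-N-methyl-2-(3,4,5-trimethoxyphenyl)acetamide, via acyl imidazole 2 (not isolated)
Conditions: CDI, CH2Cl2, rt; then MeNHOMe·HCl, rt
Reagents that add atoms: N,O-dimethylhydroxylamine hydrochloride, CNOC.Cl
Why: Activation of the acid as its acyl imidazole and aminolysis by the hydroxylamine is a standard Weinreb amide synthesis, and the released imidazole serves as the base.

**Step 2**
Reactants: 3 N-methoxy-N-methyl-2-(3,4,5-trimethoxyphenyl)acetamide; 4 ethynylmagnesium bromide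
Product: 6 1-(3,4,5-trimethoxyphenyl)but-3-yn-2-one, via magnesium hemiaminal chelate 5 (not isolated)
Conditions: THF, 0 °C; inverse quench into cold 1 M HCl
Reagents that add atoms: none
Why: In this Weinreb ketone synthesis the N,O-chelated tetrahedral adduct blocks a second addition, the weakly basic alkynyl Grignard reagent should not enolise the benzylic amide, and the acidic quench keeps the liberated hydroxylamine protonated so that it cannot add to the ynone.

**Step 3**
Reactants: 6 1-(3,4,5-trimethoxyphenyl)but-3-yn-2-one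
Product: 7 2-ethynyl-2-(3,4,5-trimethoxybenzyl)-1,3-dioxolane
Conditions: TMSOCH2CH2OTMS, TMSOTf (cat.), CH2Cl2, −78 to −20 °C; pyridine quench
Reagents that add atoms: 1,2-bis(trimethylsilyloxy)ethane, C[Si](C)(C)OCCO[Si](C)(C)C
Why: Aprotic silyl-transfer ketalisation, driven by formation of hexamethyldisiloxane, converts the carbonyl to the dioxolane at low temperature without free alcohol or water, so the alkynone terminus and the enolisable benzylic methylene should stay untouched.

**Step 4**
Reactants: 7 2-ethynyl-2-(3,4,5-trimethoxybenzyl)-1,3-dioxolane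
Product: 8 (E)-tributyl{2-[2-(3,4,5-trimethoxybenzyl)-1,3-dioxolan-2-yl]vinyl}stannane
Conditions: Bu3SnH, PdCl2(PPh3)2 (2 mol %), THF, 0 °C to rt; chromatography on Et3N-deactivated silica
Reagents that add atoms: tributyltin hydride, CCCC[SnH](CCCC)CCCC
Why: Palladium-catalysed hydrostannation (Sn–H oxidative addition to zerovalent palladium formed in situ, then syn addition across the alkyne) places tin on the unhindered terminal carbon because the neighbouring carbon is fully substituted, which should give the E-vinylstannane.

**Step 5**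
Reactants: 8 (E)-tributyl{2-[2-(3,4,5-trimethoxybenzyl)-1,3-dioxolan-2-yl]vinyl}stannane; 9 dimethyl squarate
Product: 12 rac-2,3,4-trimethoxy-4-[(E)-2-[2-(3,4,5-trimethoxybenzyl)-1,3-dioxolan-2-yl]vinyl]cyclobut-2-en-1-one, via vinyllithium 10 (not isolated), via lithium alkoxide 11 (not isolated)
Conditions: n-BuLi, THF, −78 °C; cannulate into 9, THF, −78 °C; MeOTf, −78 to 0 °C; NaHCO3 work-up, Et3N-deactivated silica
Reagents that add atoms: methyl trifluoromethanesulfonate, COS(=O)(=O)C(F)(F)F
Why: Tin–lithium exchange with retention of alkene geometry, 1,2-addition of the vinyllithium to one of the two equivalent squarate carbonyls and O-methylation of the resulting alkoxide by the hard electrophile MeOTf follow the usual preparation of 4-substituted 4-alkoxycyclobutenones, and the new carbinol centre is formed as a racemate that is of no consequence.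

**Step 6**
Reactants: 12 rac-2,3,4-trimethoxy-4-[(E)-2-[2-(3,4,5-trimethoxybenzyl)-1,3-dioxolan-2-yl]vinyl]cyclobut-2-en-1-one
Product: 15 2,3,4-trimethoxy-6-[2-(3,4,5-trimethoxybenzyl)-1,3-dioxolan-2-yl]phenol, via dienylketene 13 (not isolated), via cyclohexadienone 14 (not isolated)
Conditions: toluene (0.02 M, degassed), 110 °C, Ar, base-washed glassware
Reagents that add atoms: none
Why: Heating cleaves the C1–C4 bond of the cyclobutenone by conrotatory 4π electrocyclic opening to dienylketene 13, which closes by thermal disrotatory 6π electrocyclisation between the ketene carbon (future C8a) and the alkene terminus (future C4a) to cyclohexa-2,4-dienone 14, and enolisation of its ring C–H gives the phenol. The closest known reaction type is the Moore rearrangement of squarate-derived 4-alkenyl-4-alkoxy- or 4-hydroxycyclobutenones to monoprotected hydroquinones. Ring A is the only ring formed, a six-membered carbocycle closed by 6π electrocyclisation with one new C–C bond (C4a–C8a). No lasting stereocentre arises: the racemic carbinol carbon of 12 becomes the sp2 carbon C6, and the transient sp3 centre of 14 is lost on aromatisation. The step needs torquoselective opening with the alkenyl group turned inward toward the ketene; the donor methoxy group on C4 secures this by its preference for outward rotation, a ketene of the wrong geometry can only revert to 12, and the E alkene keeps the bulky ketal carbon on the outside of the closing terminus. In the product the former carbinol carbon with its methoxy group is C6, the two squarate enol-ether carbons are C7 and C8, and the ketene oxygen is the free C8a hydroxyl required for ring C.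

**Step 7**
Reactants: 15 2,3,4-trimethoxy-6-[2-(3,4,5-trimethoxybenzyl)-1,3-dioxolan-2-yl]phenol
Product: 16 1-(2-hydroxy-3,4,5-trimethoxyphenyl)-2-(3,4,5-trimethoxyphenyl)ethan-1-one
Conditions: 1 M HCl, THF, rt
Reagents that add atoms: water, O
Why: Acid-catalysed acetal hydrolysis should be fast because the oxocarbenium ion is stabilised by the ortho hydroxyl and the para methoxy group, and the aryl methyl ethers are inert to dilute acid.

**Step 8**
Reactants: 16 1-(2-hydroxy-3,4,5-trimethoxyphenyl)-2-(3,4,5-trimethoxyphenyl)ethan-1-one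
Product: 18 6,7,8-trimethoxy-3-(3,4,5-trimethoxyphenyl)-4H-chromen-4-one, via enaminone 17 (not isolated)
Conditions: Me2NCH(OMe)2, toluene, 100 °C; then AcOH, 80 °C
Reagents that add atoms: N,N-dimethylformamide dimethyl acetal, COC(OC)N(C)C
Why: Condensation of the activated deoxybenzoin methylene with the formamide acetal gives the enaminone, and conjugate addition of the phenol oxygen with loss of dimethylamine closes ring C, which is the standard deoxybenzoin route to isoflavones.

**Compound list**

1 | 3,4,5-trimethoxyphenylacetic acid | COc1cc(CC(=O)O)cc(OC)c1OC | starting material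
2 | 1-(1H-imidazol-1-yl)-2-(3,4,5-trimethoxyphenyl)ethan-1-one | COc1cc(CC(=O)n2ccnc2)cc(OC)c1OC | intermediate
3 | N-methoxy-N-methyl-2-(3,4,5-trimethoxyphenyl)acetamide | COc1cc(CC(=O)N(C)OC)cc(OC)c1OC | intermediate
4 | ethynylmagnesium bromide | C#C[Mg]Br | starting material
5 | rac-bromomagnesium 2-[methoxy(methyl)amino]-1-(3,4,5-trimethoxyphenyl)but-3-yn-2-olate (N,O-chelated adduct) | COc1cc(CC(O[Mg]Br)(C#C)N(C)OC)cc(OC)c1OC | intermediate
6 | 1-(3,4,5-trimethoxyphenyl)but-3-yn-2-one | COc1cc(CC(=O)C#C)cc(OC)c1OC | intermediate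
7 | 2-ethynyl-2-(3,4,5-trimethoxybenzyl)-1,3-dioxolane | COc1cc(CC2(C#C)OCCO2)cc(OC)c1OC | intermediate
8 | (E)-tributyl{2-[2-(3,4,5-trimethoxybenzyl)-1,3-dioxolan-2-yl]vinyl}stannane | CCCC[Sn](CCCC)(CCCC)/C=C/C1(Cc2cc(OC)c(OC)c(OC)c2)OCCO1 | intermediate
9 | dimethyl squarate (3,4-dimethoxycyclobut-3-ene-1,2-dione) | COC1=C(OC)C(=O)C1=O | starting material
10 | (E)-{2-[2-(3,4,5-trimethoxybenzyl)-1,3-dioxolan-2-yl]vinyl}lithium | [Li]/C=C/C1(Cc2cc(OC)c(OC)c(OC)c2)OCCO1 | intermediate
11 | rac-lithium 2,3-dimethoxy-4-oxo-1-[(E)-2-[2-(3,4,5-trimethoxybenzyl)-1,3-dioxolan-2-yl]vinyl]cyclobut-2-en-1-olate | [Li+].[O-]C1(/C=C/C2(Cc3cc(OC)c(OC)c(OC)c3)OCCO2)C(OC)=C(OC)C1=O | intermediate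
12 | rac-2,3,4-trimethoxy-4-[(E)-2-[2-(3,4,5-trimethoxybenzyl)-1,3-dioxolan-2-yl]vinyl]cyclobut-2-en-1-one | COC1=C(OC)C(OC)(/C=C/C2(Cc3cc(OC)c(OC)c(OC)c3)OCCO2)C1=O | intermediate
13 | (3Z,5E)-2,3,4-trimethoxy-6-[2-(3,4,5-trimethoxybenzyl)-1,3-dioxolan-2-yl]hexa-1,3,5-trien-1-one | O=C=C(OC)/C(OC)=C(OC)\C=C\C1(Cc2cc(OC)c(OC)c(OC)c2)OCCO1 | intermediate
14 | rac-2,3,4-trimethoxy-6-[2-(3,4,5-trimethoxybenzyl)-1,3-dioxolan-2-yl]cyclohexa-2,4-dien-1-one | O=C1C(OC)=C(OC)C(OC)=CC1C2(Cc3cc(OC)c(OC)c(OC)c3)OCCO2 | intermediate
15 | 2,3,4-trimethoxy-6-[2-(3,4,5-trimethoxybenzyl)-1,3-dioxolan-2-yl]phenol | COc1cc(C2(Cc3cc(OC)c(OC)c(OC)c3)OCCO2)c(O)c(OC)c1OC | intermediate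
16 | 1-(2-hydroxy-3,4,5-trimethoxyphenyl)-2-(3,4,5-trimethoxyphenyl)ethan-1-one | COc1cc(C(=O)Cc2cc(OC)c(OC)c(OC)c2)c(O)c(OC)c1OC | intermediate
17 | (E)-3-(dimethylamino)-1-(2-hydroxy-3,4,5-trimethoxyphenyl)-2-(3,4,5-trimethoxyphenyl)prop-2-en-1-one | COc1cc(C(=O)/C(=C/N(C)C)c2cc(OC)c(OC)c(OC)c2)c(O)c(OC)c1OC | intermediate
18 | 6,7,8-trimethoxy-3-(3,4,5-trimethoxyphenyl)-4H-chromen-4-one (CNP0330610.0) | COc1cc(-c2coc3c(OC)c(OC)c(OC)cc3c2=O)cc(OC)c1OC | target

**Summary**

Total step count: 8. Longest linear sequence: 8 steps (1 to 18); compounds 4 and 9 are purchased.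

**Steps most likely to fail**

Step 5. The tin–lithium exchange may stay incomplete, so that remaining n-BuLi adds to the squarate; a second addition to the vinylogous ester or slow O-methylation of the hindered tertiary alkoxide would also lower the return. The fallback sets out from 7 and comes back at 12. Hydrozirconation of 7 with Cp2Zr(H)Cl in THF and iodination with I2 in the same flask should give (E)-2-(2-iodovinyl)-2-(3,4,5-trimethoxybenzyl)-1,3-dioxolane F3. Iodine–lithium exchange with t-BuLi (2 equiv, Et2O, −78 °C) is irreversible and leaves no butyl nucleophile; it generates 10, which is added to 9 and methylated through 11 as before to give 12. If the methylation itself proves to be the weak point, the route described under step 6 avoids it.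

Step 3. Conjugate addition of oxygen nucleophiles to the unhindered alkynone terminus and acid-triggered oligomerisation of the enolisable ynone may outrun ketalisation of the conjugated carbonyl. The fallback sets out from 3 and comes back at 7. Addition of lithium (trimethylsilyl)acetylide (from trimethylsilylacetylene and n-BuLi, THF, −78 °C, acidic quench) to 3 should give 1-(3,4,5-trimethoxyphenyl)-4-(trimethylsilyl)but-3-yn-2-one F1, whose capped terminus is a poor acceptor. Ketalisation with ethylene glycol and TsOH in refluxing benzene with azeotropic removal of water should then give trimethyl{[2-(3,4,5-trimethoxybenzyl)-1,3-dioxolan-2-yl]ethynyl}silane F2, and K2CO3 in MeOH removes the silyl group to deliver 7.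

Step 6. Capture or oligomerisation of the ketene before it cyclises, ionisation of the tertiary allylic methyl ether on heating and air oxidation of the electron-rich phenol could all erode the ring formation. The fallback sets out from 8 and comes back at 16; it keeps the squarate ring construction but moves the C6 methylation to the end. The addition of 10 to 9 is quenched at the stage of 11 with aqueous NH4Cl instead of MeOTf to give rac-4-hydroxy-2,3-dimethoxy-4-[(E)-2-[2-(3,4,5-trimethoxybenzyl)-1,3-dioxolan-2-yl]vinyl]cyclobut-2-en-1-one F4, the parent substrate class of this rearrangement. Thermolysis in degassed toluene should give the hydroquinone 2,3-dimethoxy-5-[2-(3,4,5-trimethoxybenzyl)-1,3-dioxolan-2-yl]benzene-1,4-diol F5, kept under argon and washed with aqueous Na2S2O4. Hydrolysis of the dioxolane (1 M HCl, THF) gives 1-(2,5-dihydroxy-3,4-dimethoxyphenyl)-2-(3,4,5-trimethoxyphenyl)ethan-1-one F6. Me2SO4 (1 equiv) with K2CO3 in acetone should methylate only the 5-hydroxyl, because the 2-hydroxyl is hydrogen-bonded to the ketone, and this gives 16.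

**Further compounds**

F1 | step 3 | 1-(3,4,5-trimethoxyphenyl)-4-(trimethylsilyl)but-3-yn-2-one | COc1cc(CC(=O)C#C[Si](C)(C)C)cc(OC)c1OC
F2 | step 3 | trimethyl{[2-(3,4,5-trimethoxybenzyl)-1,3-dioxolan-2-yl]ethynyl}silane | COc1cc(CC2(C#C[Si](C)(C)C)OCCO2)cc(OC)c1OC
F3 | step 5 | (E)-2-(2-iodovinyl)-2-(3,4,5-trimethoxybenzyl)-1,3-dioxolane | COc1cc(CC2(/C=C/I)OCCO2)cc(OC)c1OC
F4 | step 6 | rac-4-hydroxy-2,3-dimethoxy-4-[(E)-2-[2-(3,4,5-trimethoxybenzyl)-1,3-dioxolan-2-yl]vinyl]cyclobut-2-en-1-one | COC1=C(OC)C(O)(/C=C/C2(Cc3cc(OC)c(OC)c(OC)c3)OCCO2)C1=O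
F5 | step 6 | 2,3-dimethoxy-5-[2-(3,4,5-trimethoxybenzyl)-1,3-dioxolan-2-yl]benzene-1,4-diol | COc1c(O)cc(C2(Cc3cc(OC)c(OC)c(OC)c3)OCCO2)c(O)c1OC
F6 | step 6 | 1-(2,5-dihydroxy-3,4-dimethoxyphenyl)-2-(3,4,5-trimethoxyphenyl)ethan-1-one | COc1c(O)cc(C(=O)Cc2cc(OC)c(OC)c(OC)c2)c(O)c1OC
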